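**Plan**

Flavan numbering is used (O1, C2, C3, C4, C4a, C5–C8, C8a). Ring A is a cyclohexa-2,4-dienone (C7=O, C6=C5, C4a=C8a) whose only sp3 carbon, C8, carries two identical prenyl groups beside the C7 carbonyl. That is the imprint of a dienylketene (ketene carbon C7) closing onto a fully substituted alkene terminus (C8).
Retrosynthetic cuts, in order: O–Si; C7–C8 (retro-6π, then retro-4π to spiro-cyclobutenone 22); C6–C7 and C5–C4a (retro-[2+2] to vinylketene 21 and methoxyacetylene 19); O1–C8a and C4–C4a of the pyran ring (cyclodehydration, C-acylation); the two C8–CH2 bonds (dianion alkylations).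
Forward: allyl acetoacetate is prenylated twice at its terminal carbon (6) and C-acylated with silyloxy acid 9. The pyran ring closes first (13), the four-membered ring second (22), ring A last (24); desilylation gives 25.
Stereochemistry: C2 comes from ethyl (S)-3-hydroxy-3-phenylpropanoate. C4 is set cis to the phenyl group by substrate-controlled Luche reduction. C8 is not stereogenic, and the spiro centre of 22 is erased in the key step.

Key step: step 12

Assumption: the β-dicarbonyl and tricarbonyl compounds (6, 11, 12) are written as keto forms although they should exist largely as chelated enols, and 22 is carried as a mixture of its two spiro epimers.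

**Route**

Step 1
Reactants: 1 allyl acetoacetate; 2 prenyl bromide
Product: 4 allyl 7-methyl-3-oxooct-6-enoate, via dilithium dianion of allyl acetoacetate 3 (not isolated)
Conditions: LDA (2.1 equiv), THF, −78 → 0 °C; 2, −78 → 0 °C; aq HCl
Reagents that add atoms: none
Why: γ-Alkylation of an acetoacetate dianion: the more basic terminal carbanion reacts with the allylic bromide while the α-carbon stays masked as the enolate, and keeping the dianion at or below 0 °C should prevent the [3,3] (Carroll-type) shift of the allyl ester from competing.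

Step 2
Reactants: 4 allyl 7-methyl-3-oxooct-6-enoate; 2 prenyl bromide
Product: 6 allyl 7-methyl-4-(3-methylbut-2-en-1-yl)-3-oxooct-6-enoate, via dilithium dianion of the monoprenyl keto ester 5 (not isolated)
Conditions: LDA (2.1 equiv), THF, −78 → 0 °C; 2, −78 → 0 °C; aq HCl
Reagents that add atoms: none
Why: A second dianion γ-alkylation: after α-enolate formation the only further acidic site is the substituted C4–H, so the second prenyl group should enter at the same carbon and give the symmetrical diprenylmethyl ketone.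

Step 3
Reactants: 7 ethyl (3S)-3-hydroxy-3-phenylpropanoate
Product: 8 ethyl (3S)-3-{[tert-butyl(dimethyl)silyl]oxy}-3-phenylpropanoate
Conditions: TBSCl, imidazole, DMF, rt
Reagents that add atoms: tert-butyldimethylsilyl chloride, CC(C)(C)[Si](C)(C)Cl
Why: Imidazole-promoted silyl ether formation protects the carbinol without touching the stereocentre.

Step 4
Reactants: 8 ethyl (3S)-3-{[tert-butyl(dimethyl)silyl]oxy}-3-phenylpropanoate
Product: 9 (3S)-3-{[tert-butyl(dimethyl)silyl]oxy}-3-phenylpropanoic acid
Conditions: LiOH, THF/MeOH/H2O, 0 °C → rt; 1 M HCl to pH 4, 0 °C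
Reagents that add atoms: lithium hydroxide, [Li+].[OH-]
Why: Ester saponification; the secondary TBS ether should tolerate cold LiOH, the C–O stereocentre is not involved, and mild acidification avoids silyl loss.

Step 5
Reactants: 9 (3S)-3-{[tert-butyl(dimethyl)silyl]oxy}-3-phenylpropanoic acid; 6 allyl 7-methyl-4-(3-methylbut-2-en-1-yl)-3-oxooct-6-enoate
Product: 11 allyl 2-[(3S)-3-{[tert-butyl(dimethyl)silyl]oxy}-3-phenylpropanoyl]-7-methyl-4-(3-methylbut-2-en-1-yl)-3-oxooct-6-enoate, via silyloxy acid chloride 10 (not isolated)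
Conditions: 1-chloro-N,N,2-trimethylprop-1-en-1-amine (Ghosez reagent), CH2Cl2, 0 °C; then 6, MgCl2, pyridine, CH2Cl2, 0 °C → rt
Reagents that add atoms: none
Why: Neutral acid chloride formation with the α-chloroenamine, then magnesium-enolate C-acylation of the β-keto ester (MgCl2/pyridine soft enolization), in which chelation directs the acyl group to the central carbon and not to oxygen.

Step 6
Reactants: 11 allyl 2-[(3S)-3-{[tert-butyl(dimethyl)silyl]oxy}-3-phenylpropanoyl]-7-methyl-4-(3-methylbut-2-en-1-yl)-3-oxooct-6-enoate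
Product: 13 allyl (2S)-6-(2,8-dimethylnona-2,7-dien-5-yl)-4-oxo-2-phenyl-3,4-dihydro-2H-pyran-5-carboxylate, via hydroxy tricarbonyl 12 (not isolated)
Conditions: 48% aq HF, MeCN, 0 °C → rt; then TsOH·H2O (cat.), 4 Å MS, CH2Cl2, rt
Reagents that add atoms: none
Why: Acidic desilylation frees the C2 hydroxyl, which adds to the enolized diprenylacetyl ketone carbon (C8a) in a six-membered hemiketalization and loses water (cyclodehydration of a δ-hydroxy-β-dicarbonyl to a 2,3-dihydro-4-pyranone), the ketone being a better electrophile than the ester under acid; the C2–O bond is not broken, so the configuration is kept.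

Step 7
Reactants: 13 allyl (2S)-6-(2,8-dimethylnona-2,7-dien-5-yl)-4-oxo-2-phenyl-3,4-dihydro-2H-pyran-5-carboxylate
Product: 14 allyl (2S,4S)-6-(2,8-dimethylnona-2,7-dien-5-yl)-4-hydroxy-2-phenyl-3,4-dihydro-2H-pyran-5-carboxylate
Conditions: NaBH4, CeCl3·7H2O, MeOH, −78 → −40 °C
Reagents that add atoms: none
Why: Luche 1,2-reduction: the cerium-modified borohydride attacks the C4 carbonyl and not the oxygen-deactivated β-carbon, along the axial trajectory of the half-chair in which phenyl is pseudo-equatorial, so the new carbinol (4S) should be pseudo-equatorial and cis to the C2 phenyl group.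

Step 8
Reactants: 14 allyl (2S,4S)-6-(2,8-dimethylnona-2,7-dien-5-yl)-4-hydroxy-2-phenyl-3,4-dihydro-2H-pyran-5-carboxylate
Product: 15 allyl (2S,4S)-4-{[tert-butyl(dimethyl)silyl]oxy}-6-(2,8-dimethylnona-2,7-dien-5-yl)-2-phenyl-3,4-dihydro-2H-pyran-5-carboxylate
Conditions: TBSOTf, 2,6-lutidine, CH2Cl2, −78 → 0 °C
Reagents that add atoms: tert-butyldimethylsilyl trifluoromethanesulfonate, CC(C)(C)[Si](C)(C)OS(=O)(=O)C(F)(F)F
Why: Silylation of a hindered secondary allylic alcohol by the silyl triflate with 2,6-lutidine as buffer; the ester-deactivated enol ether should not ionize at C4.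

Step 9
Reactants: 15 allyl (2S,4S)-4-{[tert-butyl(dimethyl)silyl]oxy}-6-(2,8-dimethylnona-2,7-dien-5-yl)-2-phenyl-3,4-dihydro-2H-pyran-5-carboxylate
Product: 16 (2S,4S)-4-{[tert-butyl(dimethyl)silyl]oxy}-6-(2,8-dimethylnona-2,7-dien-5-yl)-2-phenyl-3,4-dihydro-2H-pyran-5-carboxylic acid
Conditions: Pd(PPh3)4 (5 mol %), HCO2H, Et3N, THF, rt
Reagents that add atoms: none
Why: Tsuji–Trost deallylation with formate as hydride donor: Pd(0) ionizes only the allyl ester, the π-allyl is reduced to propene, and the silyl ether, enol ether and prenyl groups are left alone.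

Step 10
Reactants: 17 chloroacetaldehyde dimethyl acetal
Product: 19 methoxyacetylene, via sodium methoxyacetylide 18 (not isolated)
Conditions: NaNH2 (3 equiv), liq. NH3, −33 °C; evaporate NH3; sat. aq NH4Cl, −20 °C; distil into toluene at −78 °C
Reagents that add atoms: none
Why: Twofold base-induced elimination (methanol, then HCl) of the chloroacetal with sodium amide gives the sodium acetylide of methoxyacetylene, which is protonated on quench; this is the standard preparation of the alkoxyalkyne.

Step 11
Reactants: 16 (2S,4S)-4-{[tert-butyl(dimethyl)silyl]oxy}-6-(2,8-dimethylnona-2,7-dien-5-yl)-2-phenyl-3,4-dihydro-2H-pyran-5-carboxylic acid; 19 methoxyacetylene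
Product: 22 (7S,9S)-9-{[tert-butyl(dimethyl)silyl]oxy}-5-(2,8-dimethylnona-2,7-dien-5-ylidene)-3-methoxy-7-phenyl-6-oxaspiro[3.5]non-2-en-1-one (both C4 spiro epimers), via pyran acid chloride 20 (not isolated), via vinylketene 21 (not isolated)
Conditions: Ghosez reagent, CH2Cl2, 0 °C → rt; then 19 (5 equiv), Et3N (slow addition), CH2Cl2/toluene, 0 → 25 °C, closed vessel
Reagents that add atoms: none
Why: Neutral acid chloride formation, vinylogous (1,4-) dehydrochlorination by triethylamine at C8–H to the vinylketene (the usual entry from α,β-unsaturated acid chlorides) and ketene–alkoxyalkyne [2+2] cycloaddition across the ketene C=C bond, in which the nucleophilic alkyne CH carbon bonds to the ketene carbon C7 and the methoxy-bearing carbon to C4a; the spiro carbon forms as both epimers, which does not matter because it is planarized again in step 12.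

Step 12
Reactants: 22 (7S,9S)-9-{[tert-butyl(dimethyl)silyl]oxy}-5-(2,8-dimethylnona-2,7-dien-5-ylidene)-3-methoxy-7-phenyl-6-oxaspiro[3.5]non-2-en-1-one
Product: 24 (2S,4S)-4-{[tert-butyl(dimethyl)silyl]oxy}-5-methoxy-8,8-bis(3-methylbut-2-en-1-yl)-2-phenyl-3,4-dihydro-2H-chromen-7(8H)-one, via dienylketene 23 (not isolated)
Conditions: PhMe (0.01 M, degassed), 80 °C
Reagents that add atoms: none
Why: Heating should open the cyclobutenone by conrotatory 4π electrocyclic cleavage of the C4a–C7 bond to dienylketene 23; when the exocyclic C8a=C8 alkenyl arm has rotated inward, the ketene carbon C7 and the diprenylated terminus C8 are joined by a disrotatory 6π electrocyclization that closes the six-membered ring A through the new C7–C8 bond. The closest known chemistry is the second stage of the Danheiser benzannulation and the Moore rearrangement of 4-alkenylcyclobutenones; because C8 carries no hydrogen the sequence cannot continue to a phenol and stops at the cyclohexa-2,4-dienone, the thermal reverse of the Barton–Quinkert photo-opening of such dienones. No stereocentre is created: the spiro centre is destroyed, C8 bears two identical prenyl groups, and C2 and C4 are not involved. The one selectivity required is inward rotation of the alkenyl arm; ring opening is reversible, so the unproductive rotamer can reclose to 22 (either epimer) and reopen until it is drained through the irreversible 6π closure. The pyran ring holds the exocyclic C5=C4a and C8a=C8 bonds of 23 s-cis about the C4a–C8a bond, so the triene is pre-organized, and the positions of the methoxy group (C5) and the carbonyl (C7) are fixed by the connectivity of 22.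

Step 13
Reactants: 24 (2S,4S)-4-{[tert-butyl(dimethyl)silyl]oxy}-5-methoxy-8,8-bis(3-methylbut-2-en-1-yl)-2-phenyl-3,4-dihydro-2H-chromen-7(8H)-one
Product: 25 pongaflavanol, (2S,4S)-4-hydroxy-5-methoxy-8,8-bis(3-methylbut-2-en-1-yl)-2-phenyl-3,4-dihydro-2H-chromen-7(8H)-one
Conditions: TBAF, AcOH (1:1), THF, 0 °C → rt
Reagents that add atoms: none
Why: Fluoride-mediated silyl ether cleavage under acetic acid buffering, which avoids both acid that could ionize the C4 carbinol and free base that could attack the vinylogous ester.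

**Compound list**

1 | allyl acetoacetate (prop-2-en-1-yl 3-oxobutanoate) | CC(=O)CC(=O)OCC=C | starting material
2 | prenyl bromide (1-bromo-3-methylbut-2-ene) | CC(C)=CCBr | starting material
3 | dilithium dianion of allyl acetoacetate (not isolated) | C=CCOC([O-])=CC(=C)[O-].[Li+].[Li+] | intermediate
4 | allyl 7-methyl-3-oxooct-6-enoate | CC(C)=CCCC(=O)CC(=O)OCC=C | intermediate
5 | dilithium dianion of 4 (not isolated) | C=CCOC([O-])=CC([O-])=CCC=C(C)C.[Li+].[Li+] | intermediate
6 | allyl 7-methyl-4-(3-methylbut-2-en-1-yl)-3-oxooct-6-enoate | CC(C)=CCC(CC=C(C)C)C(=O)CC(=O)OCC=C | intermediate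
7 | ethyl (3S)-3-hydroxy-3-phenylpropanoate | CCOC(=O)C[C@H](O)c1ccccc1 | starting material
8 | ethyl (3S)-3-{[tert-butyl(dimethyl)silyl]oxy}-3-phenylpropanoate | CCOC(=O)C[C@@H](c1ccccc1)O[Si](C)(C)C(C)(C)C | intermediate
9 | (3S)-3-{[tert-butyl(dimethyl)silyl]oxy}-3-phenylpropanoic acid | OC(=O)C[C@@H](c1ccccc1)O[Si](C)(C)C(C)(C)C | intermediate
10 | (3S)-3-{[tert-butyl(dimethyl)silyl]oxy}-3-phenylpropanoyl chloride (not isolated) | ClC(=O)C[C@@H](c1ccccc1)O[Si](C)(C)C(C)(C)C | intermediate
11 | allyl 2-[(3S)-3-{[tert-butyl(dimethyl)silyl]oxy}-3-phenylpropanoyl]-7-methyl-4-(3-methylbut-2-en-1-yl)-3-oxooct-6-enoate | C=CCOC(=O)C(C(=O)C(CC=C(C)C)CC=C(C)C)C(=O)C[C@@H](c1ccccc1)O[Si](C)(C)C(C)(C)C | intermediate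
12 | allyl 2-[(3S)-3-hydroxy-3-phenylpropanoyl]-7-methyl-4-(3-methylbut-2-en-1-yl)-3-oxooct-6-enoate (not isolated) | C=CCOC(=O)C(C(=O)C(CC=C(C)C)CC=C(C)C)C(=O)C[C@@H](c1ccccc1)O | intermediate
13 | allyl (2S)-6-(2,8-dimethylnona-2,7-dien-5-yl)-4-oxo-2-phenyl-3,4-dihydro-2H-pyran-5-carboxylate | C=CCOC(=O)C1=C(C(CC=C(C)C)CC=C(C)C)O[C@H](c2ccccc2)CC1=O | intermediate
14 | allyl (2S,4S)-6-(2,8-dimethylnona-2,7-dien-5-yl)-4-hydroxy-2-phenyl-3,4-dihydro-2H-pyran-5-carboxylate | C=CCOC(=O)C1=C(C(CC=C(C)C)CC=C(C)C)O[C@H](c2ccccc2)C[C@@H]1O | intermediate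
15 | allyl (2S,4S)-4-{[tert-butyl(dimethyl)silyl]oxy}-6-(2,8-dimethylnona-2,7-dien-5-yl)-2-phenyl-3,4-dihydro-2H-pyran-5-carboxylate | C=CCOC(=O)C1=C(C(CC=C(C)C)CC=C(C)C)O[C@H](c2ccccc2)C[C@@H]1O[Si](C)(C)C(C)(C)C | intermediate
16 | (2S,4S)-4-{[tert-butyl(dimethyl)silyl]oxy}-6-(2,8-dimethylnona-2,7-dien-5-yl)-2-phenyl-3,4-dihydro-2H-pyran-5-carboxylic acid | OC(=O)C1=C(C(CC=C(C)C)CC=C(C)C)O[C@H](c2ccccc2)C[C@@H]1O[Si](C)(C)C(C)(C)C | intermediate
17 | chloroacetaldehyde dimethyl acetal (2-chloro-1,1-dimethoxyethane) | COC(CCl)OC | starting material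
18 | sodium methoxyacetylide (not isolated) | COC#[C-].[Na+] | intermediate
19 | methoxyacetylene (methoxyethyne), used as a cold toluene solution | COC#C | intermediate
20 | (2S,4S)-4-{[tert-butyl(dimethyl)silyl]oxy}-6-(2,8-dimethylnona-2,7-dien-5-yl)-2-phenyl-3,4-dihydro-2H-pyran-5-carbonyl chloride (not isolated) | ClC(=O)C1=C(C(CC=C(C)C)CC=C(C)C)O[C@H](c2ccccc2)C[C@@H]1O[Si](C)(C)C(C)(C)C | intermediate
21 | vinylketene [(4S,6S)-4-{[tert-butyl(dimethyl)silyl]oxy}-2-(2,8-dimethylnona-2,7-dien-5-ylidene)-6-phenyloxan-3-ylidene]methanone (not isolated) | O=C=C1C(=C(CC=C(C)C)CC=C(C)C)O[C@H](c2ccccc2)C[C@@H]1O[Si](C)(C)C(C)(C)C | intermediate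
22 | (7S,9S)-9-{[tert-butyl(dimethyl)silyl]oxy}-5-(2,8-dimethylnona-2,7-dien-5-ylidene)-3-methoxy-7-phenyl-6-oxaspiro[3.5]non-2-en-1-one: 3-methoxycyclobutenone spiro-fused at C4a to the silylated pyran with exocyclic diprenylmethylidene, both spiro epimers | COC1=CC(=O)C12[C@@H](O[Si](C)(C)C(C)(C)C)C[C@@H](c1ccccc1)OC2=C(CC=C(C)C)CC=C(C)C | intermediate
23 | dienylketene 3-[(4S,6S)-4-{[tert-butyl(dimethyl)silyl]oxy}-2-(2,8-dimethylnona-2,7-dien-5-ylidene)-6-phenyloxan-3-ylidene]-3-methoxyprop-1-en-1-one, alkenyl arm cis to the ketene (not isolated) | O=C=C/C(OC)=C1\C(=C(CC=C(C)C)CC=C(C)C)O[C@H](c2ccccc2)C[C@@H]1O[Si](C)(C)C(C)(C)C | intermediate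
24 | 4-O-TBS pongaflavanol, (2S,4S)-4-{[tert-butyl(dimethyl)silyl]oxy}-5-methoxy-8,8-bis(3-methylbut-2-en-1-yl)-2-phenyl-3,4-dihydro-2H-chromen-7(8H)-one | COC1=CC(=O)C(CC=C(C)C)(CC=C(C)C)C2=C1[C@@H](O[Si](C)(C)C(C)(C)C)C[C@@H](c1ccccc1)O2 | intermediate
25 | pongaflavanol, (2S,4S)-4-hydroxy-5-methoxy-8,8-bis(3-methylbut-2-en-1-yl)-2-phenyl-3,4-dihydro-2H-chromen-7(8H)-one | COC1=CC(=O)C(CC=C(C)C)(CC=C(C)C)C2=C1[C@@H](O)C[C@@H](c1ccccc1)O2 | target

**Step count**

Total steps: 13.
Longest linear sequence: 10 steps (7 → 8 → 9 → 11 → 13 → 14 → 15 → 16 → 22 → 24 → 25; the branch from 1 is equally long).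

**Steps most likely to fail**

1. Step 11. γ-Deprotonation of the hindered acyl chloride may be slow, and the volatile, only moderately nucleophilic alkyne may capture vinylketene 21 more slowly than the ketene closes to its fused cyclobutenone isomer or is consumed by self-reaction, so that little 22 accumulates below the temperature at which 22 itself starts to open. The fallback changes the ketenophile and the oxidation level of the two-carbon partner. It sets out from acid 16 (converted to 20 and 21 as before) and from chloroacetal 17, and comes back at 22. Chloroacetal 17 is dehydrochlorinated with KOt-Bu to 1,1-dimethoxyethene F1, a much more nucleophilic ketene acetal that can be used in large excess. Its [2+2] cycloaddition to 21 should give the spiro-fused 3,3-dimethoxycyclobutanone F2, regiochemistry again placing the oxygenated carbon on C4a. β-Elimination of methanol from F2 (basic alumina or catalytic DBU) then delivers 22.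

2. Step 6. After silyl loss the C2 hydroxyl may add to the allyl ester carbonyl instead of the hindered, α-branched ketone, so that lactonization with loss of allyl alcohol competes with pyranone formation. The fallback removes the ester before ring closure and puts it back afterwards. It sets out from tricarbonyl 11 and comes back at 13. Pd(0)-catalysed deallylation of 11 with HCO2H/Et3N gives the 2-acyl β-keto acid F3, which should lose CO2 in the flask to give the silyloxy β-diketone F4. Aqueous HF then frees the hydroxy β-diketone F5, which has no ester to lactonize onto and can only cyclodehydrate to the ester-free dihydropyranone F6. Electrophilic iodination of this vinylogous ester at C5 of the pyranone (flavan C4a; I2, pyridine, CH2Cl2) gives the 5-iodo dihydropyranone F7. Pd-catalysed alkoxycarbonylation (CO, allyl alcohol, Et3N) reinstalls the allyl ester and gives 13.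

3. Step 12. Outward rotation of the alkenyl arm gives the unproductive ketene rotamer, which, instead of reclosing, may leak irreversibly through a [1,5]-hydrogen shift from C4–H to the ketene carbon. At the temperature needed for thermal opening the gem-diprenyl dienone may also drift by [3,3] shifts of a prenyl group. The fallback replaces the ground-state thermal opening by a photochemical one, so that neither a thermally selected rotation sense nor heat is needed. It sets out from 22 and comes back at 24 and makes no new compound (F0). Irradiation of 22 (about 300 nm, degassed toluene, 0 °C, rigorously aprotic) should open the cyclobutenone in the excited state to 23, and the 6π closure to 24 then proceeds in the dark at that temperature. Dienone 24 also absorbs, but its Barton–Quinkert photo-opening only regenerates the same dienylketene, which recloses in the absence of nucleophiles.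

**Further compounds**

F1 | step 11 | 1,1-dimethoxyethene | C=C(OC)OC
F2 | step 11 | (7S,9S)-9-{[tert-butyl(dimethyl)silyl]oxy}-5-(2,8-dimethylnona-2,7-dien-5-ylidene)-3,3-dimethoxy-7-phenyl-6-oxaspiro[3.5]nonan-1-one (both spiro epimers) | COC1(OC)CC(=O)C12[C@@H](O[Si](C)(C)C(C)(C)C)C[C@@H](c1ccccc1)OC2=C(CC=C(C)C)CC=C(C)C
F3 | step 6 | 2-[(3S)-3-{[tert-butyl(dimethyl)silyl]oxy}-3-phenylpropanoyl]-7-methyl-4-(3-methylbut-2-en-1-yl)-3-oxooct-6-enoic acid | OC(=O)C(C(=O)C(CC=C(C)C)CC=C(C)C)C(=O)C[C@@H](c1ccccc1)O[Si](C)(C)C(C)(C)C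
F4 | step 6 | (1S)-1-{[tert-butyl(dimethyl)silyl]oxy}-9-methyl-6-(3-methylbut-2-en-1-yl)-1-phenyldec-8-ene-3,5-dione | CC(C)=CCC(CC=C(C)C)C(=O)CC(=O)C[C@@H](c1ccccc1)O[Si](C)(C)C(C)(C)C
F5 | step 6 | (1S)-1-hydroxy-9-methyl-6-(3-methylbut-2-en-1-yl)-1-phenyldec-8-ene-3,5-dione | CC(C)=CCC(CC=C(C)C)C(=O)CC(=O)C[C@@H](c1ccccc1)O
F6 | step 6 | (2S)-6-(2,8-dimethylnona-2,7-dien-5-yl)-2-phenyl-2,3-dihydro-4H-pyran-4-one | O=C1C=C(C(CC=C(C)C)CC=C(C)C)O[C@H](c2ccccc2)C1
F7 | step 6 | (2S)-6-(2,8-dimethylnona-2,7-dien-5-yl)-5-iodo-2-phenyl-2,3-dihydro-4H-pyran-4-one | O=C1C(I)=C(C(CC=C(C)C)CC=C(C)C)O[C@H](c2ccccc2)C1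
F0 | step 12 | none | none
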